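**Plan**
1. Retrosynthesis: cut the six O–benzyl bonds and the C3–O gallate ester; then cut the pyran bond O1–C2 and return O1 to C3, so that the chroman becomes a 2-(α-hydroxybenzyl)-2,3-dihydrobenzofuran; then carbinol → ketone; then the dihydrofuran bonds C3–C4 and C3–O1 ([4+1] of an A-ring o-quinone methide with a B-ring phenacyl ylide).
2. Forward: the A ring comes as 3,5-bis(benzyloxy)phenol and the B ring as an acetophenone. A five-membered dihydrofuran ring is closed first and is then grown into the six-membered pyran by inserting the carbinol carbon (C2) between O1 and C3; the gallate is joined next and hydrogenolysis ends the route.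
3. Enabling feature: in the precursor the A-ring oxygen O1 sits on C3 inside the strained five-membered ring, next to a benzylic C2–OH. O1 can leave as a phenoxide when the C2 alkoxide closes an oxirane, and the same phenoxide re-enters at benzylic C2, which the p-methoxyphenyl B ring activates.
4. Stereochemistry: both centres are set in one Ru-catalysed transfer hydrogenation with dynamic kinetic resolution of the racemic α-aryloxy ketone (threo, αS,2S). The ring expansion relays them by two SN2 inversions (one at C3, one at C2), which turns threo into 2,3-cis (2R,3R).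

Key step: step 5

Assumption: compounds 1, 3 and 12 are taken as catalogue chemicals (3 is otherwise one benzylation away from 3-hydroxy-4-methoxyacetophenone).

**Step 1**
Reactants: 1 3,5-bis(benzyloxy)phenol
Product: 2 3,5-bis(benzyloxy)-2-[(dimethylamino)methyl]phenol
Conditions: 37% aq. CH2O (1.0 equiv), 40% aq. Me2NH (1.1 equiv), EtOH, 0 °C → rt
Reagents that add atoms: formaldehyde C=O; dimethylamine CNC
Why: Phenolic Mannich reaction: the hydrogen-bonded phenol delivers the iminium ion to the ortho position (C2 and C6 are equivalent), whereas the para position is flanked by two benzyloxy groups; no stereocentre is formed.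

**Step 2**
Reactants: 3 1-[3-(benzyloxy)-4-methoxyphenyl]ethan-1-one
Product: 4 1-{2-[3-(benzyloxy)-4-methoxyphenyl]-2-oxoethyl}pyridin-1-ium iodide
Conditions: I2 (1.0 equiv), pyridine, 100 °C
Reagents that add atoms: pyridine c1ccncc1; iodine II
Why: Ortoleva–King reaction: α-iodination of the enolisable methyl ketone and displacement of iodide by pyridine give the phenacylpyridinium salt in one operation; the alkoxyarene ring is not iodinated by I2 without an oxidant.

**Step 3**
Reactants: 2 3,5-bis(benzyloxy)-2-[(dimethylamino)methyl]phenol; 4 1-{2-[3-(benzyloxy)-4-methoxyphenyl]-2-oxoethyl}pyridin-1-ium iodide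
Product: 8 rac-[4,6-bis(benzyloxy)-2,3-dihydro-1-benzofuran-2-yl][3-(benzyloxy)-4-methoxyphenyl]methanone, via o-quinone methide 5 (not isolated), via pyridinium ylide 6 (not isolated), via phenolate betaine 7 (not isolated)
Conditions: DBU (1.2 equiv), MeCN, reflux, Ar
Reagents that add atoms: none
Why: Formal [4+1] annulation of an o-quinone methide with a pyridinium ylide (known for phenolic Mannich bases): thermal loss of Me2NH from 2 gives 5, conjugate addition of 6 to the methide carbon gives 7, and the phenoxide displaces pyridine 5-exo-tet at the carbon α to the ketone; the new centre is formed racemic and stays enolisable, which step 4 uses.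

**Step 4**
Reactants: 8 rac-[4,6-bis(benzyloxy)-2,3-dihydro-1-benzofuran-2-yl][3-(benzyloxy)-4-methoxyphenyl]methanone
Product: 9 (S)-[(2S)-4,6-bis(benzyloxy)-2,3-dihydro-1-benzofuran-2-yl][3-(benzyloxy)-4-methoxyphenyl]methanol (threo)
Conditions: RuCl[(R,R)-TsDPEN](p-cymene) (1 mol %), HCO2H/Et3N (2:5, amine-rich), DMF, 35 °C
Reagents that add atoms: none
Why: Noyori asymmetric transfer hydrogenation under dynamic kinetic resolution (as for benzoin and α-alkoxy aryl ketones): the α-aryloxy ketone enolises in the amine-rich medium, the (R,R)-catalyst is expected to set the (αS)-carbinol by the aryl-ketone model, and the (2S)-ketone is the matched enantiomer because its Felkin–Anh mode (aryloxy C–O anti to the incoming hydride, no chelation) leads to the threo alcohol, so both stereocentres are set here.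

**Step 5**
Reactants: 9 (S)-[(2S)-4,6-bis(benzyloxy)-2,3-dihydro-1-benzofuran-2-yl][3-(benzyloxy)-4-methoxyphenyl]methanol
Product: 11 (2R,3R)-5,7-bis(benzyloxy)-2-[3-(benzyloxy)-4-methoxyphenyl]-3,4-dihydro-2H-chromen-3-ol, via cis-epoxide phenolate 10 (not isolated)
Conditions: KOtBu (0.3 equiv), 18-crown-6 (0.3 equiv), degassed DMSO (0.02 M), 95 °C, Ar; then aq. NH4Cl
Reagents that add atoms: none
Why: Proposed new method: the potassium alkoxide of 9 should attack C2 of the dihydrofuran from the rear of the C–O1 bond (3-exo-tet, inversion) and expel the A-ring oxygen as a phenoxide (pKa about 10, helped by release of five-ring strain) to give the cis-epoxide phenolate 10; this is the neighbouring-alkoxide displacement of a β-aryloxy group known from alkaline cleavage of β-O-4 aryl ethers and is Payne-like. The tethered phenoxide re-opens the oxirane either 5-exo (degenerate return to 9) or 6-endo-tet at the benzylic carbon activated by the p-methoxyphenyl ring, the known base-mediated closure of (2-hydroxybenzyl)aryloxiranes to flavan-3-ols; the net result is a 1,2-shift of O1 from C3 to C2 that inserts the carbinol carbon into the ring. No stereocentre is made afresh: C3 is inverted once when the oxirane closes and C2 once when it opens, so the threo alcohol (αS,2S) must give the 2,3-cis flavan (2R,3R), whereas an acid-mediated (oxiranium or benzylic cation) version of the same shift would be expected to end in the 2,3-trans series. All events are reversible SN2 steps, so the six-membered ring should win on thermodynamic grounds over the strained five-membered one, and sub-stoichiometric base lets the neutral alcohols, not the alkoxides, set the equilibrium. Stereochemical fidelity rests on the absence of acid or cations and on the 4'-oxygen being a methyl ether, which excludes quinone-methide epimerisation at C2; oxygen and residual ketone 8 are excluded so that no hydride transfer can scramble the carbinol centre.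

**Step 6**
Reactants: 11 (2R,3R)-5,7-bis(benzyloxy)-2-[3-(benzyloxy)-4-methoxyphenyl]-3,4-dihydro-2H-chromen-3-ol; 12 3,4,5-tris(benzyloxy)benzoic acid
Product: 13 (2R,3R)-5,7-bis(benzyloxy)-2-[3-(benzyloxy)-4-methoxyphenyl]-3,4-dihydro-2H-chromen-3-yl 3,4,5-tris(benzyloxy)benzoate
Conditions: DCC (1.5 equiv), DMAP, CH2Cl2, 0 °C → rt
Reagents that add atoms: none
Why: Steglich esterification of the secondary axial 3-OH with the protected gallic acid, routine for 3-O-galloylation of protected flavan-3-ols; no stereocentre is involved.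

**Step 7**
Reactants: 13 (2R,3R)-5,7-bis(benzyloxy)-2-[3-(benzyloxy)-4-methoxyphenyl]-3,4-dihydro-2H-chromen-3-yl 3,4,5-tris(benzyloxy)benzoate
Product: 14 4'-O-methylepicatechin-3-O-gallate
Conditions: H2 (1 atm), 20% Pd(OH)2/C, THF/MeOH, rt
Reagents that add atoms: none
Why: Hydrogenolysis of the six benzyl ethers over Pearlman's catalyst under neutral conditions, the standard last step for perbenzylated catechin gallates; the methyl ether, the ester and the cyclic benzylic C2–O1 bond are expected to survive.

**Compound list**
1 | 3,5-bis(benzyloxy)phenol | Oc1cc(OCc2ccccc2)cc(OCc2ccccc2)c1 | starting material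
2 | 3,5-bis(benzyloxy)-2-[(dimethylamino)methyl]phenol | CN(C)Cc1c(O)cc(OCc2ccccc2)cc1OCc1ccccc1 | intermediate
3 | 1-[3-(benzyloxy)-4-methoxyphenyl]ethan-1-one | CC(=O)c1ccc(OC)c(OCc2ccccc2)c1 | starting material
4 | 1-{2-[3-(benzyloxy)-4-methoxyphenyl]-2-oxoethyl}pyridin-1-ium iodide | O=C(C[n+]1ccccc1)c1ccc(OC)c(OCc2ccccc2)c1.[I-] | intermediate
5 | 3,5-bis(benzyloxy)-6-methylidenecyclohexa-2,4-dien-1-one (o-quinone methide) | C=C1C(=O)C=C(OCc2ccccc2)C=C1OCc1ccccc1 | intermediate (not isolated)
6 | pyridinium ylide of 4, 2-[3-(benzyloxy)-4-methoxyphenyl]-2-oxo-1-(pyridin-1-ium-1-yl)ethan-1-ide | O=C([CH-][n+]1ccccc1)c1ccc(OC)c(OCc2ccccc2)c1 | intermediate (not isolated)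
7 | 3,5-bis(benzyloxy)-2-{3-[3-(benzyloxy)-4-methoxyphenyl]-3-oxo-2-(pyridin-1-ium-1-yl)propyl}phenolate (betaine, racemic) | [O-]c1cc(OCc2ccccc2)cc(OCc2ccccc2)c1CC(C(=O)c1ccc(OC)c(OCc2ccccc2)c1)[n+]1ccccc1 | intermediate (not isolated)
8 | rac-[4,6-bis(benzyloxy)-2,3-dihydro-1-benzofuran-2-yl][3-(benzyloxy)-4-methoxyphenyl]methanone | O=C(C1Cc2c(OCc3ccccc3)cc(OCc3ccccc3)cc2O1)c1ccc(OC)c(OCc2ccccc2)c1 | intermediate
9 | (S)-[(2S)-4,6-bis(benzyloxy)-2,3-dihydro-1-benzofuran-2-yl][3-(benzyloxy)-4-methoxyphenyl]methanol (threo) | O[C@H]([C@@H]1Cc2c(OCc3ccccc3)cc(OCc3ccccc3)cc2O1)c1ccc(OC)c(OCc2ccccc2)c1 | intermediate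
10 | potassium 3,5-bis(benzyloxy)-2-({(2R,3S)-3-[3-(benzyloxy)-4-methoxyphenyl]oxiran-2-yl}methyl)phenolate (cis-epoxide) | [K+].[O-]c1cc(OCc2ccccc2)cc(OCc2ccccc2)c1C[C@H]1O[C@H]1c1ccc(OC)c(OCc2ccccc2)c1 | intermediate (not isolated)
11 | (2R,3R)-5,7-bis(benzyloxy)-2-[3-(benzyloxy)-4-methoxyphenyl]-3,4-dihydro-2H-chromen-3-ol (2,3-cis) | COc1ccc([C@H]2Oc3cc(OCc4ccccc4)cc(OCc4ccccc4)c3C[C@H]2O)cc1OCc1ccccc1 | intermediate
12 | 3,4,5-tris(benzyloxy)benzoic acid | OC(=O)c1cc(OCc2ccccc2)c(OCc2ccccc2)c(OCc2ccccc2)c1 | starting material
13 | (2R,3R)-5,7-bis(benzyloxy)-2-[3-(benzyloxy)-4-methoxyphenyl]-3,4-dihydro-2H-chromen-3-yl 3,4,5-tris(benzyloxy)benzoate | COc1ccc([C@H]2Oc3cc(OCc4ccccc4)cc(OCc4ccccc4)c3C[C@H]2OC(=O)c2cc(OCc3ccccc3)c(OCc3ccccc3)c(OCc3ccccc3)c2)cc1OCc1ccccc1 | intermediate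
14 | 4'-O-methylepicatechin-3-O-gallate, (2R,3R) | COc1ccc([C@H]2Oc3cc(O)cc(O)c3C[C@H]2OC(=O)c2cc(O)c(O)c(O)c2)cc1O | target

**Totals**
Total step count: 7. Longest linear sequence: 6 steps (steps 2–7 from 3, or steps 1 and 3–7 from 1).

**Steps most likely to fail**

1. Step 5 (proposed new method). The alkoxide may not displace the aryloxide below the temperature at which base-induced β-elimination opens the dihydrofuran, or the equilibrium may not lie far enough on the chroman side. Fallback with known chemistry, setting out from 1 and coming back at 11: the pyran is closed directly instead of being grown from the furan. Mitsunobu etherification (PPh3, DIAD) of 1 with 1-[3-(benzyloxy)-4-methoxyphenyl]prop-2-yn-1-ol F1 (one step from commercial 3-(benzyloxy)-4-methoxybenzaldehyde and ethynylmagnesium bromide) should give 1,3-bis(benzyloxy)-5-({1-[3-(benzyloxy)-4-methoxyphenyl]prop-2-yn-1-yl}oxy)benzene F2. Gold(I)-catalysed oxidation of the terminal alkyne with a pyridine N-oxide, with closure of the α-oxo gold carbene onto the arene (both ortho positions are equivalent), should give racemic 5,7-bis(benzyloxy)-2-[3-(benzyloxy)-4-methoxyphenyl]chroman-3-one F3. Transfer hydrogenation of this configurationally labile α-aryl ketone under dynamic kinetic resolution (Ru–TsDPEN, HCO2H/Et3N), a known route to cis-2-aryl cycloalkanols, should then give 11.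

2. Step 4. Enolisation of the α-aryloxy ketone may be slower than reduction, so that the dynamic resolution degrades to a simple kinetic resolution; or facial control at the α-centre may be incomplete, and the erythro alcohol would end as the 2,3-trans flavan. Fallback, setting out from 8 and coming back at 9: substrate-controlled Felkin–Anh reduction with L-Selectride (THF, −78 °C) should give the racemic threo alcohol F4, which is resolved by preparative chromatography on a chiral stationary phase. The unwanted enantiomer is re-oxidised to 8 with Dess–Martin periodinane and recycled.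

3. Step 1. The doubly activated ring may be aminomethylated twice or para to the hydroxyl. Fallback, setting out from 1 and coming back at 8: magnesium-phenoxide-directed ortho-formylation (MgCl2, Et3N, paraformaldehyde; Casnati–Skattebøl) should give 2,4-bis(benzyloxy)-6-hydroxybenzaldehyde F5. NaBH4 reduction should give 3,5-bis(benzyloxy)-2-(hydroxymethyl)phenol F6. F6 replaces 2 as the thermal o-quinone methide precursor under the conditions of step 3 and so returns to the route at 8.

**Further compounds**
F1 | step 5 | 1-[3-(benzyloxy)-4-methoxyphenyl]prop-2-yn-1-ol (racemic) | C#CC(O)c1ccc(OC)c(OCc2ccccc2)c1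
F2 | step 5 | 1,3-bis(benzyloxy)-5-({1-[3-(benzyloxy)-4-methoxyphenyl]prop-2-yn-1-yl}oxy)benzene (racemic) | C#CC(Oc1cc(OCc2ccccc2)cc(OCc2ccccc2)c1)c1ccc(OC)c(OCc2ccccc2)c1
F3 | step 5 | rac-5,7-bis(benzyloxy)-2-[3-(benzyloxy)-4-methoxyphenyl]chroman-3-one | COc1ccc(C2Oc3cc(OCc4ccccc4)cc(OCc4ccccc4)c3CC2=O)cc1OCc1ccccc1
F4 | step 4 | racemic threo alcohol, racemate of 9, relative configuration (αS*,2S*) | O[C@H]([C@@H]1Cc2c(OCc3ccccc3)cc(OCc3ccccc3)cc2O1)c1ccc(OC)c(OCc2ccccc2)c1
F5 | step 1 | 2,4-bis(benzyloxy)-6-hydroxybenzaldehyde | O=Cc1c(O)cc(OCc2ccccc2)cc1OCc1ccccc1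
F6 | step 1 | 3,5-bis(benzyloxy)-2-(hydroxymethyl)phenol | OCc1c(O)cc(OCc2ccccc2)cc1OCc1ccccc1
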